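**Plan**

1. Retrosynthesis cuts, in this order: the C4–C8 interflavan bond between the middle and lower units; the two gallate esters; in the upper unit C2–C1′ (ring B) and C3–O; then O1–C8a of the upper unit (Baeyer–Villiger retron); finally C3–C3a and the Cα=Cβ bond of the indanone so revealed.
2. Feature used: without O1, ring C of the upper unit is the five-membered ring of a 3-aryl-4,6-dioxygenated indan-1-one; its aryl–acyl bond C7a–C1 can take up an oxygen atom, and because C1 sits meta to both ether oxygens the new O1 completes the O1/O5/O7 pattern of ring A.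
3. Forward: (−)-epicatechin → protected 8-bromo-6-carbaldehyde; aldol condensation with an o-iodoaryl methyl ketone, borylation and Rh-catalysed closure of the indanone ring; oxygen insertion expands it to ring C (lactone); C3–OH, then C2–aryl; both gallates; C4 activation of the middle unit and C8 coupling with (+)-catechin; hydrogenolysis.
4. The indanone is closed at C3–C3a onto a ready-made aryl ketone, because acylative closure of a 3,5-dialkoxyaryl propanoate would put the ketone ortho/para to the ethers (5,7-isomer) and give the wrong A ring after oxygen insertion.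
5. Stereochemistry: middle and lower units come from (−)-epicatechin and (+)-catechin; upper C4 from the ligand-controlled Rh 1,4-arylation; upper C3 from enolate hydroxylation anti to the C4 aryl; upper C2 from arylation of the oxocarbenium ion anti to the C4 aryl; middle C4 from β attack trans to the 3-acyloxy group.

Key step: step 9

Remark (naming): α is the face of a pyran ring that carries ring B in (−)-epicatechin and β the opposite face; EC* = (2R,3R)-5,7-bis(benzyloxy)-2-[3,4-bis(benzyloxy)phenyl]-8-bromo-3-(tert-butyldiphenylsilyloxy)chroman-6-yl; G = 3,4,5-tris(benzyloxy)benzoyl; CIP letters at the interflavan carbons change when the bromine is removed, the spatial arrangement does not.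

Assumption: 1-[3,5-bis(benzyloxy)phenyl]ethanone, 4-bromo-1,2-bis(benzyloxy)benzene and 3,4,5-tris(benzyloxy)benzoic acid are taken as purchased materials.

Assumption: (R)-MonoPhos is written as the ligand antipode that gives the 3R indanone; the sense of induction is catalyst-controlled, so the other antipode is used if the opposite sense is found.

**Step 1**
Reactants: 1 (−)-epicatechin
Product: 2 5,7,3′,4′-tetra-O-benzyl-(−)-epicatechin
Conditions: BnBr, K2CO3, DMF, 0 °C → rt
Reagents that add atoms: benzyl bromide, BrCc1ccccc1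
Why: Williamson etherification in which carbonate deprotonates only the four phenols, so the secondary C3–OH and both stereocentres are left untouched.

**Step 2**
Reactants: 2 5,7,3′,4′-tetra-O-benzyl-(−)-epicatechin
Product: 3 3-O-TBDPS-5,7,3′,4′-tetra-O-benzylepicatechin
Conditions: TBDPSCl, imidazole, DMAP (cat.), DMF, 50 °C
Reagents that add atoms: tert-butyl(chloro)diphenylsilane, CC(C)(C)[Si](Cl)(c1ccccc1)c1ccccc1
Why: Silylation of the secondary alcohol, the tert-butyldiphenylsilyl ether being chosen because it should survive the chloroiminium reagent of step 4 (which can turn smaller silyl ethers into formates), the peracid, the bases and the Lewis acids that follow, and still falls to fluoride in step 14.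

**Step 3**
Reactants: 3 3-O-TBDPS-5,7,3′,4′-tetra-O-benzylepicatechin
Product: 4 8-bromo-3-O-TBDPS-5,7,3′,4′-tetra-O-benzylepicatechin
Conditions: NBS, CH2Cl2, −20 °C → rt
Reagents that add atoms: N-bromosuccinimide, BrN1C(=O)CCC1=O
Why: Electrophilic aromatic bromination, C8 being the more reactive A-ring position of benzylated flavan-3-ols, so that one equivalent of NBS should cap C8 and leave C6 as the only free position.

**Step 4**
Reactants: 4 8-bromo-3-O-TBDPS-5,7,3′,4′-tetra-O-benzylepicatechin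
Product: 6 8-bromo-3-O-TBDPS-5,7,3′,4′-tetra-O-benzylepicatechin-6-carbaldehyde, via iminium chloride 5 (not isolated)
Conditions: POCl3, DMF, 0 → 50 °C; then aq. NaOAc
Reagents that add atoms: N,N-dimethylformamide, CN(C)C=O; water, O; phosphoryl chloride, O=P(Cl)(Cl)Cl (chloride counter-ion of 5 only)
Why: Vilsmeier–Haack formylation at C6, the only unsubstituted position of the trioxygenated ring, which stays nucleophilic enough despite the bromine, followed by hydrolysis of the iminium salt on buffered work-up.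

**Step 5**
Reactants: 7 1-[3,5-bis(benzyloxy)phenyl]ethanone
Product: 8 1-[3,5-bis(benzyloxy)-2-iodophenyl]ethanone
Conditions: NIS, TFA (cat.), MeCN, rt
Reagents that add atoms: N-iodosuccinimide, IN1C(=O)CCC1=O
Why: Electrophilic aromatic iodination at the position para to one benzyloxy group and ortho to the other (C4 is flanked by two ethers and is the less accessible site), which places the halogen on the carbon that will become C3a.

**Step 6**
Reactants: 6 8-bromo-3-O-TBDPS-5,7,3′,4′-tetra-O-benzylepicatechin-6-carbaldehyde; 8 1-[3,5-bis(benzyloxy)-2-iodophenyl]ethanone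
Product: 9 (E)-1-[3,5-bis(benzyloxy)-2-iodophenyl]-3-EC*-prop-2-en-1-one
Conditions: KOH (aq), EtOH/THF, rt
Reagents that add atoms: none
Why: Claisen–Schmidt (crossed aldol) condensation in which the non-enolisable aldehyde 6 takes the enolate of methyl ketone 8 and the aldol dehydrates to the conjugated E-enone.

**Step 7**
Reactants: 9 (E)-1-[3,5-bis(benzyloxy)-2-iodophenyl]-3-EC*-prop-2-en-1-one
Product: 10 (E)-1-[3,5-bis(benzyloxy)-2-(4,4,5,5-tetramethyl-1,3,2-dioxaborolan-2-yl)phenyl]-3-EC*-prop-2-en-1-one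
Conditions: B2pin2, PdCl2(dppf) (cat.), KOAc, 1,4-dioxane, 80 °C
Reagents that add atoms: bis(pinacolato)diboron, CC1(C)OB(OC1(C)C)B1OC(C)(C)C(C)(C)O1
Why: Miyaura borylation in which Pd(0) should insert into the C–I bond next to the ketone much faster than into the electron-rich C8–Br bond flanked by two oxygens, and acetate-assisted transmetalation with the diboron should outrun carbopalladation of the enone.

**Step 8**
Reactants: 10 (E)-1-[3,5-bis(benzyloxy)-2-(pinacolboryl)phenyl]-3-EC*-prop-2-en-1-one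
Product: 11 (3R)-4,6-bis(benzyloxy)-3-EC*-indan-1-one
Conditions: [Rh(C2H4)2Cl]2 (cat.), (R)-MonoPhos, aq. K3PO4, toluene, 40 °C
Reagents that add atoms: none
Why: Rhodium(I)-catalysed intramolecular asymmetric 1,4-addition of an arylboronate to an enone (Hayashi–Miyaura type), known for 2′-boryl chalcones giving 3-aryl-1-indanones, in which the aryl–Rh species formed between the acyl group and a benzyloxy group adds to the β-carbon so that the ketone ends up meta to both ethers, and the chiral phosphoramidite selects the enone face and thereby sets C3 (R) with the remote epicatechin stereocentres as spectators.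

**Step 9**
Reactants: 11 (3R)-4,6-bis(benzyloxy)-3-EC*-indan-1-one
Product: 12 (4R)-5,7-bis(benzyloxy)-4-EC*-chroman-2-one
Conditions: mCPBA, NaHCO3, CH2Cl2, 0 °C → rt
Reagents that add atoms: 3-chloroperbenzoic acid, OOC(=O)c1cccc(Cl)c1
Why: The peracid adds to the C1 carbonyl to give the Criegee adduct, and the C1–C7a bond, which can lie antiperiplanar to the O–O bond, shifts to oxygen with loss of 3-chlorobenzoate, so that oxygen is inserted between the aryl carbon and the carbonyl carbon (Baeyer–Villiger oxidation). The closest known case is the oxidation of 1-indanones, 3-aryl-1-indanones included, to 3,4-dihydrocoumarins with aryl migration. The six-membered lactone ring, the future ring C of the upper unit, arises by ring expansion through this 1,2-shift of C7a from carbon to oxygen, which forms the O1–C8a bond, and not by an exo or endo cyclisation. No stereocentre is created, and C4 (old C3), which is β to the carbonyl and takes no part in the shift, is carried over unchanged. The step needs aryl rather than methylene migration, which the higher migratory aptitude of aryl against a primary alkyl group provides, and it needs oxidation of the ketone in preference to the arenes: the carbonyl is meta to both benzyloxy groups and keeps normal ketone electrophilicity, the indanone ring is deactivated by the acyl group, the A ring of the epicatechin unit is fully substituted, and the bicarbonate buffer and low temperature hold back acid-promoted arene hydroxylation and silyl loss.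

**Step 10**
Reactants: 12 (4R)-5,7-bis(benzyloxy)-4-EC*-chroman-2-one
Product: 14 (3R,4R)-5,7-bis(benzyloxy)-3-hydroxy-4-EC*-chroman-2-one, via potassium enolate 13 (not isolated)
Conditions: KHMDS, THF, −78 °C; 2-(phenylsulfonyl)-3-phenyloxaziridine, −78 °C; AcOH
Reagents that add atoms: 2-(phenylsulfonyl)-3-phenyloxaziridine (Davis reagent), O=S(=O)(c1ccccc1)N1OC1c1ccccc1; potassium bis(trimethylsilyl)amide, C[Si](C)(C)[N-][Si](C)(C)C.[K+] (its potassium is found in 13 only)
Why: Enolate α-hydroxylation with an N-sulfonyloxaziridine, in which the potassium enolate, kept at −78 °C to avoid opening to the ketene phenoxide, should be attacked on the face opposite the bulky C4 aryl group, which sets C3 (R) trans to C4.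

**Step 11**
Reactants: 14 (3R,4R)-5,7-bis(benzyloxy)-3-hydroxy-4-EC*-chroman-2-one
Product: 15 (3R,4R)-5,7-bis(benzyloxy)-3-(tert-butyldimethylsilyloxy)-4-EC*-chroman-2-one
Conditions: TBSOTf, 2,6-lutidine, CH2Cl2, −78 → 0 °C
Reagents that add atoms: tert-butyldimethylsilyl triflate, CC(C)(C)[Si](C)(C)OS(=O)(=O)C(F)(F)F
Why: Silylation with the silyl triflate, which this hindered α-hydroxy lactone needs, gives an ether that protects C3–O through the hydride and Lewis acid steps and is later removed together with the TBDPS group.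

**Step 12**
Reactants: 15 (3R,4R)-5,7-bis(benzyloxy)-3-(tert-butyldimethylsilyloxy)-4-EC*-chroman-2-one
Product: 17 (3R,4R)-2-acetoxy-5,7-bis(benzyloxy)-3-(tert-butyldimethylsilyloxy)-4-EC*-chroman (C2 epimers), via aluminium lactolate 16 (not isolated)
Conditions: DIBAL-H, CH2Cl2, −78 °C; then pyridine, DMAP, Ac2O, −78 → 0 °C
Reagents that add atoms: acetic anhydride, CC(=O)OC(C)=O; diisobutylaluminium hydride, CC(C)C[AlH]CC(C)C (its aluminium is found in 16 only)
Why: Reductive acetylation of a lactone, in which DIBAL-H at −78 °C should stop at the aluminium hemiacetal of the reactive aryl lactone and this is acetylated in the same flask before it can open to the hydroxy aldehyde, giving the lactol acetate as oxocarbenium precursor (the C2 configuration is irrelevant).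

**Step 13**
Reactants: 17 (3R,4R)-2-acetoxy-5,7-bis(benzyloxy)-3-(tert-butyldimethylsilyloxy)-4-EC*-chroman
Product: 18 3-O-TBS-5,7,3′,4′-tetra-O-benzylepicatechin-(4β→6)-8-bromo-3-O-TBDPS-5,7,3′,4′-tetra-O-benzylepicatechin
Conditions: [3,4-(BnO)2C6H3]2Zn [from ArBr, n-BuLi, Et2O, −78 °C; ZnCl2 (0.5 equiv)], TMSOTf, CH2Cl2/Et2O, −78 → −40 °C
Reagents that add atoms: bis[3,4-bis(benzyloxy)phenyl]zinc, C(Oc1ccc([Zn]c2ccc(OCc3ccccc3)c(OCc3ccccc3)c2)cc1OCc1ccccc1)c1ccccc1, made in the flask from 4-bromo-1,2-bis(benzyloxy)benzene, Brc1ccc(OCc2ccccc2)c(OCc2ccccc2)c1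
Why: Lewis-acid-promoted substitution of a lactol acetate by an organozinc reagent through the cyclic oxocarbenium ion (C-aryl glycoside-type arylation), in which the aryl–zinc bond outcompetes the electron-rich arene positions as nucleophile and fixes the 3,4-dioxygenation of ring B, and the aryl group should enter C2 anti to the pseudoaxial C4 aryl group, which is also the 1,2-cis mode of six-membered oxocarbenium ions bearing an adjacent alkoxy group, so that C2 becomes R (2α-aryl, 2,3-cis and 2,4-trans as in a 4β-substituted epicatechin).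

**Step 14**
Reactants: 18 3-O-TBS-5,7,3′,4′-tetra-O-benzylepicatechin-(4β→6)-8-bromo-3-O-TBDPS-5,7,3′,4′-tetra-O-benzylepicatechin
Product: 19 5,7,3′,4′-tetra-O-benzylepicatechin-(4β→6)-8-bromo-5,7,3′,4′-tetra-O-benzylepicatechin
Conditions: TBAF, THF, rt → 40 °C
Reagents that add atoms: none
Why: Fluoride-mediated desilylation removes the TBS and TBDPS ethers together and frees both C3 hydroxyls, no other group in 18 being fluoride-labile.

**Step 15**
Reactants: 19 5,7,3′,4′-tetra-O-benzylepicatechin-(4β→6)-8-bromo-5,7,3′,4′-tetra-O-benzylepicatechin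
Product: 20 3-O-G-5,7,3′,4′-tetra-O-benzylepicatechin-(4β→6)-8-bromo-3-O-G-5,7,3′,4′-tetra-O-benzylepicatechin
Conditions: 3,4,5-tris(benzyloxy)benzoic acid, DCC, DMAP, CH2Cl2, rt
Reagents that add atoms: 3,4,5-tris(benzyloxy)benzoic acid, OC(=O)c1cc(OCc2ccccc2)c(OCc2ccccc2)c(OCc2ccccc2)c1
Why: Steglich esterification (DCC/DMAP) of the two secondary axial hydroxyls, the only free hydroxyls at this stage, with the benzyl-protected gallic acid.

**Step 16**
Reactants: 20 3-O-G-5,7,3′,4′-tetra-O-benzylepicatechin-(4β→6)-8-bromo-3-O-G-5,7,3′,4′-tetra-O-benzylepicatechin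
Product: 21 3-O-G-5,7,3′,4′-tetra-O-benzylepicatechin-(4β→6)-8-bromo-4β-(2-ethoxyethoxy)-3-O-G-5,7,3′,4′-tetra-O-benzylepicatechin
Conditions: DDQ, 2-ethoxyethanol, CH2Cl2, rt
Reagents that add atoms: 2-ethoxyethanol, CCOCCO
Why: DDQ-mediated benzylic oxidation of a flavan at C4 with capture of the cation by the alcohol, in which hydride should be taken from the C4 methylene of the bromo unit, whose axial C–H is aligned with its A ring, whereas the upper C4–H is a buried methine lying near the plane of its A ring, and the alkoxy group enters trans to the 3-acyloxy group (4β), a centre that is ionised again in step 18.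

**Step 17**
Reactants: 22 (+)-catechin
Product: 23 5,7,3′,4′-tetra-O-benzyl-(+)-catechin
Conditions: BnBr, K2CO3, DMF, 0 °C → rt
Reagents that add atoms: benzyl bromide, BrCc1ccccc1
Why: Williamson etherification of the four phenols under carbonate, which leaves the C3–OH and both stereocentres untouched.

**Step 18**
Reactants: 21 3-O-G-5,7,3′,4′-tetra-O-benzylepicatechin-(4β→6)-8-bromo-4β-(2-ethoxyethoxy)-3-O-G-5,7,3′,4′-tetra-O-benzylepicatechin; 23 5,7,3′,4′-tetra-O-benzyl-(+)-catechin (excess)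
Product: 24 protected trimer
Conditions: TMSOTf (cat.), CH2Cl2, −78 °C
Reagents that add atoms: none
Why: Lewis-acid-promoted flavan-4-yl cation/arene coupling (Friedel–Crafts-type procyanidin coupling), in which ionisation of the 4-alkoxy group is assisted by the neighbouring 3-O-acyl group, C8 of benzylated catechin is its most nucleophilic position, attack on the β face trans to the 3-acyloxy group sets the middle C4 with the 4β→8 bond, and the excess of 23 suppresses self-condensation through the free upper A ring.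

**Step 19**
Reactants: 24 protected trimer
Product: 25 CNP0112921.1
Conditions: H2 (1 atm), Pd(OH)2/C, THF/MeOH/H2O, rt
Reagents that add atoms: none
Why: Catalytic hydrogenolysis cleaves the eighteen benzyl ethers and the aryl C–Br bond in one operation, while the gallate esters, the interflavan bonds and all stereocentres are untouched.

**Compound list**

1 | (−)-epicatechin, (2R,3R)-2-(3,4-dihydroxyphenyl)chroman-3,5,7-triol | O[C@@H]1Cc2c(O)cc(O)cc2O[C@@H]1c1ccc(O)c(O)c1 | starting material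
2 | 5,7,3′,4′-tetra-O-benzyl-(−)-epicatechin | O[C@@H]1Cc2c(OCc3ccccc3)cc(OCc3ccccc3)cc2O[C@@H]1c1ccc(OCc2ccccc2)c(OCc2ccccc2)c1 | intermediate
3 | 3-O-(tert-butyldiphenylsilyl)-5,7,3′,4′-tetra-O-benzylepicatechin | CC(C)(C)[Si](c1ccccc1)(c1ccccc1)O[C@@H]1Cc2c(OCc3ccccc3)cc(OCc3ccccc3)cc2O[C@@H]1c1ccc(OCc2ccccc2)c(OCc2ccccc2)c1 | intermediate
4 | 8-bromo-3-O-TBDPS-5,7,3′,4′-tetra-O-benzylepicatechin | CC(C)(C)[Si](c1ccccc1)(c1ccccc1)O[C@@H]1Cc2c(OCc3ccccc3)cc(OCc3ccccc3)c(Br)c2O[C@@H]1c1ccc(OCc2ccccc2)c(OCc2ccccc2)c1 | intermediate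
5 | C6 N,N-dimethyliminium chloride of 4 (EC*–CH=NMe2+ Cl−) | CC(C)(C)[Si](c1ccccc1)(c1ccccc1)O[C@@H]1Cc2c(OCc3ccccc3)c(C=[N+](C)C)c(OCc3ccccc3)c(Br)c2O[C@@H]1c1ccc(OCc2ccccc2)c(OCc2ccccc2)c1.[Cl-] | intermediate
6 | 8-bromo-3-O-TBDPS-5,7,3′,4′-tetra-O-benzylepicatechin-6-carbaldehyde (EC*–CHO) | CC(C)(C)[Si](c1ccccc1)(c1ccccc1)O[C@@H]1Cc2c(OCc3ccccc3)c(C=O)c(OCc3ccccc3)c(Br)c2O[C@@H]1c1ccc(OCc2ccccc2)c(OCc2ccccc2)c1 | intermediate
7 | 1-[3,5-bis(benzyloxy)phenyl]ethanone | CC(=O)c1cc(OCc2ccccc2)cc(OCc2ccccc2)c1 | starting material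
8 | 1-[3,5-bis(benzyloxy)-2-iodophenyl]ethanone | CC(=O)c1cc(OCc2ccccc2)cc(OCc2ccccc2)c1I | intermediate
9 | (E)-1-[3,5-bis(benzyloxy)-2-iodophenyl]-3-EC*-prop-2-en-1-one | O=C(/C=C/c1c(OCc2ccccc2)c(Br)c3c(c1OCc1ccccc1)C[C@@H](O[Si](c1ccccc1)(c1ccccc1)C(C)(C)C)[C@@H](c1ccc(OCc2ccccc2)c(OCc2ccccc2)c1)O3)c1cc(OCc2ccccc2)cc(OCc2ccccc2)c1I | intermediate
10 | (E)-1-[3,5-bis(benzyloxy)-2-(4,4,5,5-tetramethyl-1,3,2-dioxaborolan-2-yl)phenyl]-3-EC*-prop-2-en-1-one | O=C(/C=C/c1c(OCc2ccccc2)c(Br)c3c(c1OCc1ccccc1)C[C@@H](O[Si](c1ccccc1)(c1ccccc1)C(C)(C)C)[C@@H](c1ccc(OCc2ccccc2)c(OCc2ccccc2)c1)O3)c1cc(OCc2ccccc2)cc(OCc2ccccc2)c1B1OC(C)(C)C(C)(C)O1 | intermediate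
11 | (3R)-4,6-bis(benzyloxy)-3-EC*-indan-1-one | O=C1C[C@@H](c2c(OCc3ccccc3)c(Br)c3c(c2OCc2ccccc2)C[C@@H](O[Si](c2ccccc2)(c2ccccc2)C(C)(C)C)[C@@H](c2ccc(OCc4ccccc4)c(OCc4ccccc4)c2)O3)c2c(OCc3ccccc3)cc(OCc3ccccc3)cc21 | intermediate
12 | (4R)-5,7-bis(benzyloxy)-4-EC*-chroman-2-one | O=C1C[C@@H](c2c(OCc3ccccc3)c(Br)c3c(c2OCc2ccccc2)C[C@@H](O[Si](c2ccccc2)(c2ccccc2)C(C)(C)C)[C@@H](c2ccc(OCc4ccccc4)c(OCc4ccccc4)c2)O3)c2c(OCc3ccccc3)cc(OCc3ccccc3)cc2O1 | intermediate
13 | potassium enolate of 12 (potassium (4R)-5,7-bis(benzyloxy)-4-EC*-4H-chromen-2-olate) | [K+].[O-]C1=C[C@@H](c2c(OCc3ccccc3)c(Br)c3c(c2OCc2ccccc2)C[C@@H](O[Si](c2ccccc2)(c2ccccc2)C(C)(C)C)[C@@H](c2ccc(OCc4ccccc4)c(OCc4ccccc4)c2)O3)c2c(OCc3ccccc3)cc(OCc3ccccc3)cc2O1 | intermediate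
14 | (3R,4R)-5,7-bis(benzyloxy)-3-hydroxy-4-EC*-chroman-2-one (3α-OH, 4β-aryl, trans) | O[C@@H]1[C@@H](c2c(OCc3ccccc3)c(Br)c3c(c2OCc2ccccc2)C[C@@H](O[Si](c2ccccc2)(c2ccccc2)C(C)(C)C)[C@@H](c2ccc(OCc4ccccc4)c(OCc4ccccc4)c2)O3)c2c(OCc3ccccc3)cc(OCc3ccccc3)cc2OC1=O | intermediate
15 | (3R,4R)-5,7-bis(benzyloxy)-3-(tert-butyldimethylsilyloxy)-4-EC*-chroman-2-one | CC(C)(C)[Si](C)(C)O[C@@H]1[C@@H](c2c(OCc3ccccc3)c(Br)c3c(c2OCc2ccccc2)C[C@@H](O[Si](c2ccccc2)(c2ccccc2)C(C)(C)C)[C@@H](c2ccc(OCc4ccccc4)c(OCc4ccccc4)c2)O3)c2c(OCc3ccccc3)cc(OCc3ccccc3)cc2OC1=O | intermediate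
16 | diisobutylaluminium lactolate of 15 (2-O-Al(iBu)2 hemiacetal, C2 epimers) | CC(C)(C)[Si](C)(C)O[C@@H]1[C@@H](c2c(OCc3ccccc3)c(Br)c3c(c2OCc2ccccc2)C[C@@H](O[Si](c2ccccc2)(c2ccccc2)C(C)(C)C)[C@@H](c2ccc(OCc4ccccc4)c(OCc4ccccc4)c2)O3)c2c(OCc3ccccc3)cc(OCc3ccccc3)cc2OC1O[Al](CC(C)C)CC(C)C | intermediate
17 | (3R,4R)-2-acetoxy-5,7-bis(benzyloxy)-3-(tert-butyldimethylsilyloxy)-4-EC*-chroman (C2 epimers) | CC(C)(C)[Si](C)(C)O[C@@H]1[C@@H](c2c(OCc3ccccc3)c(Br)c3c(c2OCc2ccccc2)C[C@@H](O[Si](c2ccccc2)(c2ccccc2)C(C)(C)C)[C@@H](c2ccc(OCc4ccccc4)c(OCc4ccccc4)c2)O3)c2c(OCc3ccccc3)cc(OCc3ccccc3)cc2OC1OC(C)=O | intermediate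
18 | 3-O-TBS-5,7,3′,4′-tetra-O-benzylepicatechin-(4β→6)-8-bromo-3-O-TBDPS-5,7,3′,4′-tetra-O-benzylepicatechin (upper unit 2α-aryl, 3α-O, 4β-aryl; 2R,3R,4R) | CC(C)(C)[Si](C)(C)O[C@@H]1[C@@H](c2c(OCc3ccccc3)c(Br)c3c(c2OCc2ccccc2)C[C@@H](O[Si](c2ccccc2)(c2ccccc2)C(C)(C)C)[C@@H](c2ccc(OCc4ccccc4)c(OCc4ccccc4)c2)O3)c2c(OCc3ccccc3)cc(OCc3ccccc3)cc2O[C@@H]1c1ccc(OCc2ccccc2)c(OCc2ccccc2)c1 | intermediate
19 | 5,7,3′,4′-tetra-O-benzylepicatechin-(4β→6)-8-bromo-5,7,3′,4′-tetra-O-benzylepicatechin (both 3-OH free) | O[C@@H]1[C@@H](c2c(OCc3ccccc3)c(Br)c3c(c2OCc2ccccc2)C[C@@H](O)[C@@H](c2ccc(OCc4ccccc4)c(OCc4ccccc4)c2)O3)c2c(OCc3ccccc3)cc(OCc3ccccc3)cc2O[C@@H]1c1ccc(OCc2ccccc2)c(OCc2ccccc2)c1 | intermediate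
20 | 3-O-[3,4,5-tris(benzyloxy)benzoyl]-5,7,3′,4′-tetra-O-benzylepicatechin-(4β→6)-8-bromo-3-O-[3,4,5-tris(benzyloxy)benzoyl]-5,7,3′,4′-tetra-O-benzylepicatechin | O=C(O[C@@H]1[C@@H](c2c(OCc3ccccc3)c(Br)c3c(c2OCc2ccccc2)C[C@@H](OC(=O)c2cc(OCc4ccccc4)c(OCc4ccccc4)c(OCc4ccccc4)c2)[C@@H](c2ccc(OCc4ccccc4)c(OCc4ccccc4)c2)O3)c2c(OCc3ccccc3)cc(OCc3ccccc3)cc2O[C@@H]1c1ccc(OCc2ccccc2)c(OCc2ccccc2)c1)c1cc(OCc2ccccc2)c(OCc2ccccc2)c(OCc2ccccc2)c1 | intermediate
21 | 20 carrying a 4β-(2-ethoxyethoxy) group at C4 of the bromo unit | O=C(O[C@@H]1[C@@H](c2c(OCc3ccccc3)c(Br)c3c(c2OCc2ccccc2)[C@H](OCCOCC)[C@@H](OC(=O)c2cc(OCc4ccccc4)c(OCc4ccccc4)c(OCc4ccccc4)c2)[C@@H](c2ccc(OCc4ccccc4)c(OCc4ccccc4)c2)O3)c2c(OCc3ccccc3)cc(OCc3ccccc3)cc2O[C@@H]1c1ccc(OCc2ccccc2)c(OCc2ccccc2)c1)c1cc(OCc2ccccc2)c(OCc2ccccc2)c(OCc2ccccc2)c1 | intermediate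
22 | (+)-catechin, (2R,3S)-2-(3,4-dihydroxyphenyl)chroman-3,5,7-triol | O[C@H]1Cc2c(O)cc(O)cc2O[C@@H]1c1ccc(O)c(O)c1 | starting material
23 | 5,7,3′,4′-tetra-O-benzyl-(+)-catechin | O[C@H]1Cc2c(OCc3ccccc3)cc(OCc3ccccc3)cc2O[C@@H]1c1ccc(OCc2ccccc2)c(OCc2ccccc2)c1 | intermediate
24 | protected trimer | O=C(O[C@@H]1[C@@H](c2c(OCc3ccccc3)c(Br)c3c(c2OCc2ccccc2)[C@H](c2c(OCc4ccccc4)cc(OCc4ccccc4)c4c2O[C@H](c2ccc(OCc5ccccc5)c(OCc5ccccc5)c2)[C@@H](O)C4)[C@@H](OC(=O)c2cc(OCc4ccccc4)c(OCc4ccccc4)c(OCc4ccccc4)c2)[C@@H](c2ccc(OCc4ccccc4)c(OCc4ccccc4)c2)O3)c2c(OCc3ccccc3)cc(OCc3ccccc3)cc2O[C@@H]1c1ccc(OCc2ccccc2)c(OCc2ccccc2)c1)c1cc(OCc2ccccc2)c(OCc2ccccc2)c(OCc2ccccc2)c1 | intermediate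
25 | CNP0112921.1 (upper unit 2R,3R,4S; middle unit 2R,3R,4R; lower unit 2R,3S) | O=C(O[C@@H]1[C@@H](c2c(O)cc3c(c2O)[C@H](c2c(O)cc(O)c4c2O[C@H](c2ccc(O)c(O)c2)[C@@H](O)C4)[C@@H](OC(=O)c2cc(O)c(O)c(O)c2)[C@@H](c2ccc(O)c(O)c2)O3)c2c(O)cc(O)cc2O[C@@H]1c1ccc(O)c(O)c1)c1cc(O)c(O)c(O)c1 | target

**Totals**

Total step count: 19.
Longest linear sequence: 17 steps (steps 1–4, 6–16, 18 and 19, from (−)-epicatechin).

**Steps most likely to fail**

Step 8 (with its preparation in step 7). The β-aryl group of the enone carries two ortho benzyloxy groups, so insertion of the enone into the aryl–rhodium bond may be slow and face discrimination by the ligand poor. The hindered arylpalladium species of step 7 may also cyclise or be reduced before it is borylated. The fallback closes the same C3–C3a bond by a polarised Nazarov cyclisation, that is by electrophilic attack on the same ring carbon, which lies ortho and para to the two ether oxygens. It sets out from aldehyde 6 and ketone 7. Ketone 7 is C-acylated with diallyl carbonate and NaH to give allyl 3-[3,5-bis(benzyloxy)phenyl]-3-oxopropanoate F1. Knoevenagel condensation of this ester with 6 (piperidinium acetate, toluene, reflux with removal of water) gives allyl 2-[3,5-bis(benzyloxy)benzoyl]-3-EC*-prop-2-enoate F2. Cu(OTf)2 with a C2-symmetric bis(oxazoline) ligand in 1,2-dichloroethane should then close the five-membered ring to allyl (3R)-4,6-bis(benzyloxy)-1-oxo-3-EC*-indane-2-carboxylate F3, the chelated chiral Lewis acid governing the sense of ring closure and hence C3. Pd(PPh3)4 and morpholine remove the allyl ester with decarboxylation, and the route is rejoined at indanone 11.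

Step 13. The aryl group may enter C2 with insufficient or reversed facial selectivity, or the oxocarbenium ion may lose the C3 proton to give the 4H-chromene. The fallback reverses the order in which the two C2 substituents are introduced, so that hydride, not aryl, is the group delivered to the cation. It sets out from lactone 15. 3,4-Bis(benzyloxy)phenyllithium (from the bromide and t-BuLi) is added at −78 °C to give (3R,4R)-2-[3,4-bis(benzyloxy)phenyl]-5,7-bis(benzyloxy)-3-(tert-butyldimethylsilyloxy)-2-hydroxy-4-EC*-chroman F4, which is in equilibrium with its open hydroxy ketone form. Ionic hydrogenation with Et3SiH and BF3·OEt2 at −40 °C then reduces the 2-aryl oxocarbenium ion. If nucleophiles prefer the face syn to the C4 aryl group, which is the case in which the direct arylation gives the C2 epimer, hydride takes that face and the aryl group is left on the α face, and the route is rejoined at flavan 18.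

Step 9. Peracid addition to the aryl ketone may be slow, and electrophilic oxygen transfer to the benzyloxy-substituted arenes may then compete. The fallback keeps the oxygen insertion into the C1–C7a bond but reaches the Criegee adduct in a different way: bis(trimethylsilyl) peroxide with catalytic TMSOTf in CH2Cl2 at −78 → −20 °C. Here the carbonyl group, not the oxidant, is activated, and the silyl peroxide is a nucleophilic reagent that should leave electron-rich arenes alone. It sets out from indanone 11 and comes back at lactone 12, and makes no new compound (F0).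

**Further compounds**

F1 | step 8 | allyl 3-[3,5-bis(benzyloxy)phenyl]-3-oxopropanoate | C=CCOC(=O)CC(=O)c1cc(OCc2ccccc2)cc(OCc2ccccc2)c1
F2 | step 8 | allyl 2-[3,5-bis(benzyloxy)benzoyl]-3-EC*-prop-2-enoate (E/Z mixture) | C=CCOC(=O)C(=Cc1c(OCc2ccccc2)c(Br)c3c(c1OCc1ccccc1)C[C@@H](O[Si](c1ccccc1)(c1ccccc1)C(C)(C)C)[C@@H](c1ccc(OCc2ccccc2)c(OCc2ccccc2)c1)O3)C(=O)c1cc(OCc2ccccc2)cc(OCc2ccccc2)c1
F3 | step 8 | allyl (3R)-4,6-bis(benzyloxy)-1-oxo-3-EC*-indane-2-carboxylate (C2 epimers) | O=C1C(C(=O)OCC=C)[C@@H](c2c(OCc3ccccc3)c(Br)c3c(c2OCc2ccccc2)C[C@@H](O[Si](c2ccccc2)(c2ccccc2)C(C)(C)C)[C@@H](c2ccc(OCc4ccccc4)c(OCc4ccccc4)c2)O3)c2c(OCc3ccccc3)cc(OCc3ccccc3)cc21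
F0 | step 9 | none | none
F4 | step 13 | (3R,4R)-2-[3,4-bis(benzyloxy)phenyl]-5,7-bis(benzyloxy)-3-(tert-butyldimethylsilyloxy)-2-hydroxy-4-EC*-chroman (C2 epimers) | CC(C)(C)[Si](C)(C)O[C@@H]1[C@@H](c2c(OCc3ccccc3)c(Br)c3c(c2OCc2ccccc2)C[C@@H](O[Si](c2ccccc2)(c2ccccc2)C(C)(C)C)[C@@H](c2ccc(OCc4ccccc4)c(OCc4ccccc4)c2)O3)c2c(OCc3ccccc3)cc(OCc3ccccc3)cc2OC1(O)c1ccc(OCc2ccccc2)c(OCc2ccccc2)c1
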